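The earlier runs and the new flask stem from a simulated flask with made-up constants.

**Reading time.** You read these flasks at 30 h, so this note is for that hour.

| flask | substrate | partner | temperature | remark | time |
|---|---|---|---|---|---|
| oak | 0.40 M | 0.16 M | 35 °C | run made earlier |  |
| maple | 0.40 M | 0.55 M | 60 °C | run made earlier |  |
| larch | 0.24 M | 0.28 M | 35 °C | run made earlier |  |
| autumn | 0.10 M | 0.400 M | 40 °C |  | 30 h |
| spring | 0.40 M | 0.280 M | 40 °C |  | 30 h |
| midnight | 0.40 M | 0.280 M | 80 °C |  | 30 h |
| noon | 0.25 M | 0.200 M | 60 °C |  | 30 h |
| winter | 0.25 M | 0.800 M | 40 °C |  | 30 h |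

| run | time / h | product / % | substrate / % |
|---|---|---|---|
| oak | 2.50 | 4 | 29 |
| oak | 6.00 | 18 | 3 |
| oak | 12.0 | 28 | 2 |
| oak | 30.0 | 36 | 0 |
| maple | 3.00 | 78 | 0 |
| maple | 6.00 | 77 | 1 |
| maple | 10.0 | 74 | 1 |
| maple | 12.0 | 76 | 0 |
| larch | 4.00 | 20 | 13 |
| larch | 10.0 | 48 | 0 |
| larch | 20.0 | 68 | 1 |
| larch | 30.0 | 73 | 0 |

(each reading ± 1.5 percentage points)



* the flasks by amount of product, in percent of the substrate charged, highest first, at 30 h (autumn / spring / midnight / noon / winter)
* the amount of product, in percent of the substrate charged of the flask you put first, at 30 h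
* the amount of product, in percent of the substrate charged of the flask you put last, at 30 h

**The fork.** Follow one substrate molecule. The maple run shows substrate at 0% by 3.00 h, yet product stays near 76%. So a molecule waits in an unseen form, then closes with partner, and can open again. I take its odds of standing as product as a constant times the unused partner. In maple the odds are 3.17 on 0.246 M of unused partner. That ratio, 12.9 /M, is the closing constant, the equilibrium constant of the last step.

**Don't warm.** The larch run, still creeping at 30.0 h, reads 25.8 /M, higher than maple. Maple is hotter, so I read the closing constant as falling with heat: do not warm these flasks.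

**My reckoning.** Noon stands at maple's 60 °C. Maple was flat by 3.00 h, far shorter than 30 h. So I put the closing constant on noon's charges and expect 49.5% product.

**The forecast.** It gives winter > autumn > spring > noon > midnight, with 93% first and 43% last. Its ground for the plateaus: “I read this as a reversible final step”.

**The flasks.** They give winter > autumn > spring > noon > midnight, with 94.1% first and 41.3% last.

    open intermediate + second intermediate ⇌ product (K = 28.0 /M, k = 2.15 × 10⁻⁴ /M/s, Ea = 76.0 kJ/mol, ΔH = −35.0 kJ/mol)
    partner → second intermediate (k = 4.94 × 10⁻⁴ /s, Ea = 95.0 kJ/mol)
    substrate → open intermediate (k = 2.52 × 10⁻⁴ /s, Ea = 90.0 kJ/mol)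
    (constants at 40 °C)

Early in winter, near 0.390 h, partner passes into second intermediate with half-life 0.39 h, while substrate passes into open intermediate with half-life 0.76 h by that step alone. By 15.0 h winter holds 93.9% product. At 30.0 h the closing step in winter relaxes in 1.46 h, both ways together, short against 30 h, which is thermodynamic control, and longer standing adds nothing to winter's product. Noon ends with odds 0.965, and the closing constant times its 0.0772 M of second intermediate gives 0.996. Midnight's ratio stands lower than the closing constant, at 6.11 /M.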